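**Plan**

1. Numbering: carbocycle C1–C14 (C1 lactone CH, C2 lactone OCH, C3=C4(Me), C6=C7, C8 carbinol, C11–C12 epoxide, C13 CHOAc); C15(=C17) and C16 (C=O) complete the lactone. Enabling feature: the lactone oxygen lies between C16 and the secondary, allylic C2, so the five-membered lactone is the oxygen-insertion product of a C1–C2–C16–C15 cyclobutanone cis-fused to the 14-membered ring.
2. Cuts (retro): C13–OAc and C15=C17; O–C2/O–C16 (Baeyer–Villiger); C5–C6 (allyl–alkenyl Stille ring closure); C3=C4 (Wittig); C1–C15 and C2–C16 (allene [2+2] on a temporary six-membered lactone tying C13–O to C3); C13–C14 (allylboration); C11=C12 (Z-olefination); C6–C10 from geraniol.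
3. Forward: geraniol → C6–C13 epoxy aldehyde → allylation, acrylate, metathesis (temporary lactone) → photocycloaddition (cyclobutane) → lactol Wittig opens the tether → Stille closure of the 14-membered ring → oxidation and Baeyer–Villiger (γ-lactone) → C13 reduction, methylenation, acetylation.
4. Stereochemistry: C8 from Sharpless epoxidation of geraniol (C–O bond kept); C11/C12 from Sharpless epoxidation of a Z-allylic alcohol (in the target C10 and C13 are cis on the epoxide); C1/C2 from the cis-selective photocycloaddition anti to a temporary 13S centre set by allylboration; C13 (R) from chelation-controlled reduction of the 13-ketone after the key step; olefin geometries from Wittig and hydrostannation.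

Key step: step 23

Assumption: the target is (1S,2S,3E,6E,8S,11S,12S,13R) in the numbering above; C6–C7 is carried as a C-silylated alkyne until ring closure.

**Route**

Step 1
Reactants: 1 geraniol
Product: 2 (2S,3S)-2,3-epoxygeraniol
Conditions: Ti(OiPr)4 (5 mol%), L-(+)-diethyl tartrate (7 mol%), tBuOOH, 4 Å MS, CH2Cl2, −20 °C
Reagents that add atoms: tert-butyl hydroperoxide CC(C)(C)OO
Why: Sharpless asymmetric epoxidation of the allylic alcohol: the titanium–L-(+)-tartrate complex delivers oxygen to one face of the 2,3-olefin only, giving the 2S,3S epoxide whose C3 becomes C8 (S), while the isolated 6,7-olefin is not touched.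

Step 2
Reactants: 2 (2S,3S)-2,3-epoxygeraniol
Product: 3 (2R,3S)-1-chloro-2,3-epoxy-3,7-dimethyloct-6-ene
Conditions: PPh3, CCl4, NaHCO3, reflux
Reagents that add atoms: carbon tetrachloride ClC(Cl)(Cl)Cl
Why: Appel chlorination converts the primary alcohol into the chloride under near-neutral conditions that leave the epoxide intact.

Step 3
Reactants: 3 (2R,3S)-1-chloro-2,3-epoxy-3,7-dimethyloct-6-ene
Product: 5 (S)-3,7-dimethyl-1-(triethylsilyl)-3-(triethylsilyloxy)oct-6-en-1-yne, via dilithium alkoxide acetylide 4 (not isolated)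
Conditions: nBuLi (3.3 equiv), THF, −40 °C; then Et3SiOTf (2.3 equiv), −78 → 0 °C
Reagents that add atoms: triethylsilyl trifluoromethanesulfonate CC[Si](CC)(CC)OS(=O)(=O)C(F)(F)F
Why: Base-induced elimination of a 2,3-epoxy chloride (deprotonation at CHCl with epoxide opening, then loss of HCl) gives the tertiary propargylic alkoxide without breaking the C8–O bond, so C8 stays S, and the alkoxide and the acetylide are both silylated in the same flask.

Step 4
Reactants: 5 (S)-3,7-dimethyl-1-(triethylsilyl)-3-(triethylsilyloxy)oct-6-en-1-yne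
Product: 6 (S)-4-methyl-6-(triethylsilyl)-4-(triethylsilyloxy)hex-5-ynal (C6–C11 aldehyde)
Conditions: O3, CH2Cl2, −78 °C; then PPh3
Reagents that add atoms: ozone [O-][O+]=O
Why: Ozonolysis with reductive work-up cleaves the electron-rich trisubstituted olefin, the silylalkyne and silyl ether being inert to ozone at −78 °C.

Step 5
Reactants: 6 (S)-4-methyl-6-(triethylsilyl)-4-(triethylsilyloxy)hex-5-ynal; 7 ethyl 2-[bis(2,2,2-trifluoroethoxy)phosphoryl]propanoate
Product: 8 ethyl (2Z,6S)-2,6-dimethyl-8-(triethylsilyl)-6-(triethylsilyloxy)oct-2-en-7-ynoate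
Conditions: KN(SiMe3)2, 18-crown-6, THF, −78 °C
Reagents that add atoms: none
Why: Still–Gennari variant of the Horner–Wadsworth–Emmons olefination: the trifluoroethyl phosphonate gives the Z-trisubstituted enoate (C13 cis to C10) under kinetic control, which the cis-epoxide of the target requires.

Step 6
Reactants: 8 ethyl (2Z,6S)-2,6-dimethyl-8-(triethylsilyl)-6-(triethylsilyloxy)oct-2-en-7-ynoate
Product: 9 (2Z,6S)-2,6-dimethyl-8-(triethylsilyl)-6-(triethylsilyloxy)oct-2-en-7-yn-1-ol
Conditions: iBu2AlH, CH2Cl2, −78 °C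
Reagents that add atoms: none
Why: 1,2-Reduction of the enoate to the allylic alcohol with an aluminium hydride at low temperature keeps the Z geometry.

Step 7
Reactants: 9 (2Z,6S)-2,6-dimethyl-8-(triethylsilyl)-6-(triethylsilyloxy)oct-2-en-7-yn-1-ol
Product: 10 C6–C13 epoxy alcohol, (2R,3S,6S)-2,3-epoxy-2,6-dimethyl-8-(triethylsilyl)-6-(triethylsilyloxy)oct-7-yn-1-ol (epoxide configured as in the target)
Conditions: Ti(OiPr)4 (10 mol%), D-(−)-diethyl tartrate (12 mol%), tBuOOH, 4 Å MS, CH2Cl2, −20 °C
Reagents that add atoms: tert-butyl hydroperoxide CC(C)(C)OO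
Why: Sharpless asymmetric epoxidation of the Z-allylic alcohol: D-(−)-tartrate delivers oxygen to the face that gives the 11S,12R epoxide (C10 and C13 cis), under reagent control and independent of the remote C8 centre.

Step 8
Reactants: 10 C6–C13 epoxy alcohol
Product: 11 C6–C13 epoxy aldehyde (C13 = CHO on the fully substituted epoxide carbon C12)
Conditions: Dess–Martin periodinane, NaHCO3, CH2Cl2, 0 °C
Reagents that add atoms: none
Why: Dess–Martin oxidation of the primary alcohol under buffered conditions; the α-carbon C12 is fully substituted, so the epoxy aldehyde cannot epimerise.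

Step 9
Reactants: 11 C6–C13 epoxy aldehyde; 12 (−)-B-allyldiisopinocampheylborane (reagent derived from (+)-α-pinene)
Product: 13 13S homoallylic alcohol (allyl adduct of 11; C13–OH, C14H2, terminal vinyl)
Conditions: Et2O, −78 °C; then NaOH, H2O2
Reagents that add atoms: none
Why: Brown allylboration through a chair transition state: the reagent derived from (+)-α-pinene attacks the Si face of the aldehyde and sets C13 as S, on purpose the epimer of the target, because this centre only steers step 12 and is reset in step 24.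

Step 10
Reactants: 13 13S homoallylic alcohol; 14 acryloyl chloride
Product: 15 acrylate ester of 13
Conditions: iPr2NEt, DMAP (cat.), CH2Cl2, 0 °C
Reagents that add atoms: none
Why: Acylation of the hindered secondary alcohol with an acid chloride and amine base (esterification) installs the second olefin for ring closure.

Step 11
Reactants: 15 acrylate ester of 13
Product: 16 6-substituted 5,6-dihydro-2H-pyran-2-one (temporary lactone O–C13–C14–C1=C2–C3(=O))
Conditions: second-generation Grubbs catalyst RuCl2(=CHPh)(PCy3)(H2IMes) (5 mol%), CH2Cl2 (5 mM), 40 °C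
Reagents that add atoms: none
Why: Ring-closing olefin metathesis of the acrylate with the allyl terminus forms the six-membered unsaturated lactone with loss of ethylene, the hindered silylalkyne staying out of enyne metathesis.

Step 12
Reactants: 16 6-substituted 5,6-dihydro-2H-pyran-2-one; 17 allene
Product: 18 cis-fused 8-methylene-3-oxabicyclo[4.2.0]octan-2-one (C16(=CH2) on C2, C15H2 on C1, cyclobutane anti to the C13 side chain)
Conditions: hν (medium-pressure Hg lamp, quartz), acetone, −78 °C
Reagents that add atoms: none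
Why: Enone-type [2+2] photocycloaddition with allene, head-to-head (central allene carbon to C2, α to the carbonyl): the six-membered ring enforces the cis C1/C2 fusion, and the first bond forms at C1 on the face trans to the pseudo-equatorial C13 side chain, so the 13S centre sets C1 and C2 as in the target.

Step 13
Reactants: 18 cis-fused 8-methylene lactone
Product: 20 all-cis 8-hydroxy-3-oxabicyclo[4.2.0]octan-2-one (C16 cyclobutanol), via β-keto lactone 19 (not isolated)
Conditions: O3, CH2Cl2/MeOH, −78 °C; then NaBH4, −78 → 0 °C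
Reagents that add atoms: ozone [O-][O+]=O
Why: Ozonolysis of the 1,1-disubstituted olefin and immediate borohydride reduction: hydride adds to the convex face of the strained β-keto lactone before retro-Claisen opening can occur, giving the all-cis cyclobutanol (this C16 centre is erased in step 22).

Step 14
Reactants: 20 C16 cyclobutanol lactone
Product: 21 C16 triethylsilyl ether of 20
Conditions: Et3SiOTf, 2,6-lutidine, CH2Cl2, −78 °C
Reagents that add atoms: triethylsilyl trifluoromethanesulfonate CC[Si](CC)(CC)OS(=O)(=O)C(F)(F)F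
Why: Silylation of the cyclobutanol (silyl triflate, hindered base) blocks retro-aldol opening of the four-membered ring once C3 becomes an aldehyde.

Step 15
Reactants: 21 C16 triethylsilyl ether lactone
Product: 22 lactol (C3 hemiacetal, mixture of anomers)
Conditions: iBu2AlH (1.1 equiv), CH2Cl2, −78 °C
Reagents that add atoms: none
Why: Partial reduction of the lactone to the lactol, the tetrahedral aluminium alkoxide being stable at −78 °C.

Step 16
Reactants: 22 lactol; 23 ethyl 2-(triphenylphosphoranylidene)propanoate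
Product: 24 hydroxy enoate (C5 ethyl ester, E-C3=C4(Me), free 13S-OH, cis-cyclobutane with C16–OSiEt3)
Conditions: toluene, 80 °C
Reagents that add atoms: none
Why: Wittig olefination of the open hydroxy-aldehyde form of the lactol with a stabilised α-methyl ylide gives the E-trisubstituted C3=C4 enoate and frees the C13 hydroxyl, the neutral conditions avoiding oxa-Michael reclosure and epimerisation at C2.

Step 17
Reactants: 24 hydroxy enoate
Product: 25 C5 allylic alcohol (C5 and C13 diol)
Conditions: iBu2AlH (3.5 equiv), CH2Cl2, −78 °C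
Reagents that add atoms: none
Why: 1,2-Reduction of the enoate to the C5 allylic alcohol at −78 °C, where the epoxide is not opened.

Step 18
Reactants: 25 C5 allylic alcohol
Product: 26 tetraol with terminal alkyne (C5, C8, C13, C16 hydroxyls; C6≡C7–H)
Conditions: Bu4NF, THF, 0 °C → rt
Reagents that add atoms: none
Why: Fluoride-mediated desilylation cleaves the alkynyl C–Si bond and both silyl ethers in one operation, exposing the terminal alkyne and the two carbinols to be oxidised later.

Step 19
Reactants: 26 tetraol with terminal alkyne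
Product: 27 (E)-alkenylstannane (C6–SnBu3, E-C6=C7)
Conditions: Bu3SnH, PdCl2(PPh3)2 (3 mol%), THF, 0 °C
Reagents that add atoms: tributyltin hydride CCCC[SnH](CCCC)CCCC
Why: Palladium-catalysed syn-hydrostannation of the terminal alkyne: the fully substituted propargylic carbon C8 directs tin to the terminal carbon and gives the E-alkenylstannane at C6.

Step 20
Reactants: 27 (E)-alkenylstannane
Product: 28 C5 allylic acetate of 27
Conditions: AcCl (1.05 equiv), 2,4,6-collidine, CH2Cl2, −78 °C
Reagents that add atoms: acetyl chloride CC(=O)Cl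
Why: Selective acetylation of the primary allylic hydroxyl over the two secondary and the tertiary hydroxyls with acetyl chloride and collidine at −78 °C.

Step 21
Reactants: 28 C5 allylic acetate
Product: 29 macrocyclic triol (14-membered ring cis-fused to the C16 cyclobutanol; 8-OH, 13S-OH, 3E,6E)
Conditions: Pd2(dba)3 (10 mol%), AsPh3, LiCl, NMP, 40 °C, 1 mM (slow addition)
Reagents that add atoms: none
Why: Intramolecular Stille coupling of the allylic acetate with the alkenylstannane through a π-allylpalladium intermediate: C–C bond formation at the unhindered C5 terminus closes the 14-membered ring with both olefin geometries retained.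

Step 22
Reactants: 29 macrocyclic triol
Product: 30 macrocycle-fused cis-cyclobutanone (C16 ketone, 13-ketone, free 8-OH, 11,12-epoxide)
Conditions: Dess–Martin periodinane (3 equiv), NaHCO3, CH2Cl2, 0 °C → rt
Reagents that add atoms: none
Why: Dess–Martin oxidation of both secondary alcohols under buffered conditions gives the cyclobutanone and the 13-ketone while the tertiary C8 hydroxyl is inert, the temporary C13 and C16 centres being erased.

Step 23
Reactants: 30 macrocycle-fused cis-cyclobutanone
Product: 31 cis-fused γ-lactone (O between C16 and C2; 13-ketone, free 8-OH, no exo-methylene)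
Conditions: 30% H2O2, NaOH, THF/MeOH, 0 °C; then pH 6 buffer
Reagents that add atoms: hydrogen peroxide OO
Why: Hydroperoxide anion adds to the strained C16 carbonyl to give a Criegee adduct and the C2–C16 bond migrates to oxygen with loss of hydroxide, which is the alkaline-peroxide Baeyer–Villiger oxidation of a cyclobutanone, a known reaction type. The five-membered lactone arises by ring expansion (1,2-shift of C2 from C16 to O) and not by a cyclisation, so the C1–C2 ring fusion is carried over unchanged. No stereocentre is created: migration proceeds with retention, so the cis fusion and the C2 configuration fixed in step 12 reappear in the lactone. Regioselectivity (C2 over C15) follows from C2 being secondary and allylic while C15 is primary. Chemoselectivity rests on the nucleophilic oxidant, which neither epoxidises the isolated C3=C4 and C6=C7 olefins nor opens the epoxide, and on ring strain, which lets only the four-membered ketone rearrange while the unstrained, hindered 13-ketone adds peroxide reversibly at most. Epimerisation at the enolisable C2 should be outrun by the fast oxidation at 0 °C and a buffered work-up.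

Step 24
Reactants: 31 cis-fused γ-lactone with 13-ketone
Product: 32 13R-hydroxy lactone
Conditions: Zn(BH4)2, Et2O, −20 °C
Reagents that add atoms: none
Why: Chelation-controlled hydride reduction of the α,β-epoxy ketone: zinc bridges the ketone and epoxide oxygens and hydride adds to the face away from C11, giving the anti epoxy alcohol (13R), while the lactone is not reduced.

Step 25
Reactants: 32 13R-hydroxy lactone
Product: 35 α-methylene lactone diol (13-deacetyl target), via Mannich base 33 (not isolated), via trimethylammonium iodide 34 (not isolated)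
Conditions: LiN(SiMe3)2 (3.3 equiv), THF, −78 °C, then CH2=NMe2+ I−; MeI, THF/MeOH, rt; then aq. NaHCO3
Reagents that add atoms: N,N-dimethylmethyleneiminium iodide C=[N+](C)C.[I-]
Why: Eschenmoser methylenation: Mannich reaction of the lithium lactone enolate (C15 is its only enolisable position) with the iminium salt, N-methylation and elimination of trimethylamine give the exocyclic C15=C17 olefin.

Step 26
Reactants: 35 α-methylene lactone diol
Product: 36 target, (1S,2S,3E,6E,8S,11S,12S,13R)-13-acetoxy-11,12-epoxy-8-hydroxycembra-3,6,15(17)-trien-16,2-olide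
Conditions: Ac2O, pyridine, DMAP (cat.), CH2Cl2, 0 °C
Reagents that add atoms: acetic anhydride CC(=O)OC(C)=O
Why: DMAP-catalysed acetylation of the secondary C13 hydroxyl, the tertiary C8 hydroxyl being unreactive at 0 °C.

**Compound list**

1 | geraniol | CC(C)=CCC/C(C)=C/CO | starting material
2 | (2S,3S)-2,3-epoxygeraniol | OC[C@@H]1O[C@@]1(C)CCC=C(C)C | intermediate
3 | (2R,3S)-1-chloro-2,3-epoxy-3,7-dimethyloct-6-ene | ClC[C@@H]1O[C@@]1(C)CCC=C(C)C | intermediate
4 | dilithium alkoxide acetylide of (S)-3,7-dimethyloct-6-en-1-yn-3-ol | [Li+].[Li+].[C-]#C[C@@](C)([O-])CCC=C(C)C | intermediate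
5 | (S)-3,7-dimethyl-1-(triethylsilyl)-3-(triethylsilyloxy)oct-6-en-1-yne | CC[Si](CC)(CC)C#C[C@@](C)(O[Si](CC)(CC)CC)CCC=C(C)C | intermediate
6 | (S)-4-methyl-6-(triethylsilyl)-4-(triethylsilyloxy)hex-5-ynal | CC[Si](CC)(CC)C#C[C@@](C)(O[Si](CC)(CC)CC)CCC=O | intermediate
7 | ethyl 2-[bis(2,2,2-trifluoroethoxy)phosphoryl]propanoate | CCOC(=O)C(C)P(=O)(OCC(F)(F)F)OCC(F)(F)F | starting material
8 | ethyl (2Z,6S)-2,6-dimethyl-8-(triethylsilyl)-6-(triethylsilyloxy)oct-2-en-7-ynoate | CC[Si](CC)(CC)C#C[C@@](C)(O[Si](CC)(CC)CC)CC/C=C(/C)C(=O)OCC | intermediate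
9 | (2Z,6S)-2,6-dimethyl-8-(triethylsilyl)-6-(triethylsilyloxy)oct-2-en-7-yn-1-ol | CC[Si](CC)(CC)C#C[C@@](C)(O[Si](CC)(CC)CC)CC/C=C(/C)CO | intermediate
10 | C6–C13 epoxy alcohol, (2R,3S,6S)-2,3-epoxy-2,6-dimethyl-8-(triethylsilyl)-6-(triethylsilyloxy)oct-7-yn-1-ol | CC[Si](CC)(CC)C#C[C@@](C)(O[Si](CC)(CC)CC)CC[C@@H]1O[C@]1(C)CO | intermediate
11 | C6–C13 epoxy aldehyde | CC[Si](CC)(CC)C#C[C@@](C)(O[Si](CC)(CC)CC)CC[C@@H]1O[C@]1(C)C=O | intermediate
12 | (−)-B-allyldiisopinocampheylborane | C=CCB([C@@H]1C[C@@H]2C[C@H]([C@H]1C)C2(C)C)[C@@H]1C[C@@H]2C[C@H]([C@H]1C)C2(C)C | starting material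
13 | 13S homoallylic alcohol | CC[Si](CC)(CC)C#C[C@@](C)(O[Si](CC)(CC)CC)CC[C@@H]1O[C@]1(C)[C@@H](O)CC=C | intermediate
14 | acryloyl chloride | C=CC(=O)Cl | starting material
15 | acrylate ester of 13 | CC[Si](CC)(CC)C#C[C@@](C)(O[Si](CC)(CC)CC)CC[C@@H]1O[C@]1(C)[C@@H](OC(=O)C=C)CC=C | intermediate
16 | 6-substituted 5,6-dihydro-2H-pyran-2-one | CC[Si](CC)(CC)C#C[C@@](C)(O[Si](CC)(CC)CC)CC[C@@H]1O[C@]1(C)[C@@H]2CC=CC(=O)O2 | intermediate
17 | allene (propa-1,2-diene) | C=C=C | starting material
18 | cis-fused 8-methylene-3-oxabicyclo[4.2.0]octan-2-one photoadduct | CC[Si](CC)(CC)C#C[C@@](C)(O[Si](CC)(CC)CC)CC[C@@H]1O[C@]1(C)[C@@H]2C[C@H]3CC(=C)[C@H]3C(=O)O2 | intermediate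
19 | β-keto lactone (8-oxo analogue of 18) | CC[Si](CC)(CC)C#C[C@@](C)(O[Si](CC)(CC)CC)CC[C@@H]1O[C@]1(C)[C@@H]2C[C@H]3CC(=O)[C@H]3C(=O)O2 | intermediate
20 | all-cis C16 cyclobutanol lactone | CC[Si](CC)(CC)C#C[C@@](C)(O[Si](CC)(CC)CC)CC[C@@H]1O[C@]1(C)[C@@H]2C[C@H]3C[C@@H](O)[C@H]3C(=O)O2 | intermediate
21 | C16 triethylsilyl ether of 20 | CC[Si](CC)(CC)C#C[C@@](C)(O[Si](CC)(CC)CC)CC[C@@H]1O[C@]1(C)[C@@H]2C[C@H]3C[C@@H](O[Si](CC)(CC)CC)[C@H]3C(=O)O2 | intermediate
22 | lactol (anomer mixture at C3) | CC[Si](CC)(CC)C#C[C@@](C)(O[Si](CC)(CC)CC)CC[C@@H]1O[C@]1(C)[C@@H]2C[C@H]3C[C@@H](O[Si](CC)(CC)CC)[C@H]3C(O)O2 | intermediate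
23 | ethyl 2-(triphenylphosphoranylidene)propanoate | CCOC(=O)C(C)=P(c1ccccc1)(c1ccccc1)c1ccccc1 | starting material
24 | hydroxy enoate (E-C3=C4, C5 ethyl ester) | CC[Si](CC)(CC)C#C[C@@](C)(O[Si](CC)(CC)CC)CC[C@@H]1O[C@]1(C)[C@@H](O)C[C@H]2C[C@@H](O[Si](CC)(CC)CC)[C@H]2/C=C(\C)C(=O)OCC | intermediate
25 | C5 allylic alcohol | CC[Si](CC)(CC)C#C[C@@](C)(O[Si](CC)(CC)CC)CC[C@@H]1O[C@]1(C)[C@@H](O)C[C@H]2C[C@@H](O[Si](CC)(CC)CC)[C@H]2/C=C(\C)CO | intermediate
26 | tetraol with terminal alkyne | C#C[C@@](C)(O)CC[C@@H]1O[C@]1(C)[C@@H](O)C[C@H]2C[C@@H](O)[C@H]2/C=C(\C)CO | intermediate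
27 | (E)-alkenylstannane | CCCC[Sn](CCCC)(CCCC)/C=C/[C@@](C)(O)CC[C@@H]1O[C@]1(C)[C@@H](O)C[C@H]2C[C@@H](O)[C@H]2/C=C(\C)CO | intermediate
28 | C5 allylic acetate | CCCC[Sn](CCCC)(CCCC)/C=C/[C@@](C)(O)CC[C@@H]1O[C@]1(C)[C@@H](O)C[C@H]2C[C@@H](O)[C@H]2/C=C(\C)COC(C)=O | intermediate
29 | macrocyclic triol (cyclobutanol-fused 14-membered ring) | C1[C@@H](O)[C@H]2/C=C(\C)C/C=C/[C@@](C)(O)CC[C@@H]3O[C@]3(C)[C@@H](O)C[C@@H]12 | intermediate
30 | macrocycle-fused cis-cyclobutanone with 13-ketone | C1C(=O)[C@H]2/C=C(\C)C/C=C/[C@@](C)(O)CC[C@@H]3O[C@]3(C)C(=O)C[C@@H]12 | intermediate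
31 | cis-fused γ-lactone with 13-ketone | C1C(=O)O[C@H]2/C=C(\C)C/C=C/[C@@](C)(O)CC[C@@H]3O[C@]3(C)C(=O)C[C@@H]12 | intermediate
32 | 13R-hydroxy lactone | C1C(=O)O[C@H]2/C=C(\C)C/C=C/[C@@](C)(O)CC[C@@H]3O[C@]3(C)[C@H](O)C[C@@H]12 | intermediate
33 | Mannich base (C15–CH2NMe2, trans to C14) | CN(C)C[C@@H]1C(=O)O[C@H]2/C=C(\C)C/C=C/[C@@](C)(O)CC[C@@H]3O[C@]3(C)[C@H](O)C[C@@H]12 | intermediate
34 | trimethylammonium iodide of 33 | C[N+](C)(C)C[C@@H]1C(=O)O[C@H]2/C=C(\C)C/C=C/[C@@](C)(O)CC[C@@H]3O[C@]3(C)[C@H](O)C[C@@H]12.[I-] | intermediate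
35 | α-methylene lactone diol (13-deacetyl target) | C=C1C(=O)O[C@H]2/C=C(\C)C/C=C/[C@@](C)(O)CC[C@@H]3O[C@]3(C)[C@H](O)C[C@@H]12 | intermediate
36 | CNP0288879.2 | C=C1C(=O)O[C@H]2/C=C(\C)C/C=C/[C@@](C)(O)CC[C@@H]3O[C@]3(C)[C@H](OC(C)=O)C[C@@H]12 | target

**Totals and risks**

Total step count: 26. Longest linear sequence: 26 steps (geraniol to target).

Step 12 (photocycloaddition). The excited lactone may not discriminate well between its two faces, because the C13 side chain is remote from C2; head-to-tail addition and allene polymerisation may also compete. Fallback: the four-membered ring is built by a thermal keteniminium–olefin [2+2] on the allyl group instead. Setting out from 13, silylation (Et3SiOTf, 2,6-lutidine) gives the triethylsilyl ether F1. The keteniminium salt generated from the separately prepared amide (E)-N,N-dimethyl-4-methyl-5-(triethylsilyloxy)pent-3-enamide F2 (Tf2O, 2,4,6-collidine, ClCH2CH2Cl) should add to the terminal olefin of F1 with C16 bonding to C15 and C2 to C1. Aqueous NaHCO3 hydrolysis would then give the 2-alkenylcyclobutanone F3; facial control is given up here, so its C1/C2 isomers would have to be separated. NaBH4 reduction gives the all-cis cyclobutanol F4, and Bu4NF removes all silyl groups to come back to the route at 26.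

Step 21 (macrocyclic Stille coupling). Oligomerisation may outpace ring closure, transmetalation of the hindered alkenylstannane may be slow, and protodestannylation or O-allylation by a free hydroxyl may consume the π-allyl intermediate. Fallback: the ring is closed by olefin metathesis at C6=C7 instead. Setting out from 26, semihydrogenation of the alkyne (H2, Pd/CaCO3 poisoned with Pb(OAc)2, quinoline) gives the vinyl carbinol F5. Selective acetylation (AcCl, collidine, −78 °C) gives the C5 allylic acetate F6. Intermolecular Stille coupling with tributyl(vinyl)stannane (Pd2(dba)3, LiCl, DMF) gives the 1,4-diene F7. Ring-closing metathesis with the second-generation Hoveyda–Grubbs catalyst RuCl2(=CH–C6H4-2-OiPr)(H2IMes) at high dilution, where the quaternary C8 should favour the E olefin, comes back to the route at 29.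

Step 23 (Baeyer–Villiger oxidation). Hydroperoxide may add to or cleave the 13-ketone, and base may enolise the epoxy ketone or C2 before oxygen is inserted. Fallback: oxygen is inserted while C13 is still a carbinol. Setting out from 29, sterically selective oxidation of the unhindered cyclobutanol (TEMPO cat., PhI(OAc)2, CH2Cl2) gives the 13S-hydroxy cyclobutanone F8. Its Baeyer–Villiger oxidation (H2O2, NaOH, −10 °C) gives the 13S-hydroxy lactone F9, and Dess–Martin oxidation of F9 comes back to the route at 31.

**Further compounds**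

F1 | step 12 | triethylsilyl ether of 13 | CC[Si](CC)(CC)C#C[C@@](C)(O[Si](CC)(CC)CC)CC[C@@H]1O[C@]1(C)[C@@H](O[Si](CC)(CC)CC)CC=C
F2 | step 12 | (E)-N,N-dimethyl-4-methyl-5-(triethylsilyloxy)pent-3-enamide | CN(C)C(=O)C/C=C(\C)CO[Si](CC)(CC)CC
F3 | step 12 | cis-2-alkenyl-3-alkylcyclobutanone (silyl-protected) | CC[Si](CC)(CC)C#C[C@@](C)(O[Si](CC)(CC)CC)CC[C@@H]1O[C@]1(C)[C@@H](O[Si](CC)(CC)CC)C[C@H]2CC(=O)[C@H]2/C=C(\C)CO[Si](CC)(CC)CC
F4 | step 12 | all-cis cyclobutanol from F3 | CC[Si](CC)(CC)C#C[C@@](C)(O[Si](CC)(CC)CC)CC[C@@H]1O[C@]1(C)[C@@H](O[Si](CC)(CC)CC)C[C@H]2C[C@@H](O)[C@H]2/C=C(\C)CO[Si](CC)(CC)CC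
F5 | step 21 | vinyl carbinol tetraol (C6=C7 terminal olefin) | C=C[C@@](C)(O)CC[C@@H]1O[C@]1(C)[C@@H](O)C[C@H]2C[C@@H](O)[C@H]2/C=C(\C)CO
F6 | step 21 | C5 allylic acetate of F5 | C=C[C@@](C)(O)CC[C@@H]1O[C@]1(C)[C@@H](O)C[C@H]2C[C@@H](O)[C@H]2/C=C(\C)COC(C)=O
F7 | step 21 | 1,4-diene (C5-vinylated) triol | C=C[C@@](C)(O)CC[C@@H]1O[C@]1(C)[C@@H](O)C[C@H]2C[C@@H](O)[C@H]2/C=C(\C)CC=C
F8 | step 23 | macrocycle-fused cis-cyclobutanone with 13S-hydroxyl | C1C(=O)[C@H]2/C=C(\C)C/C=C/[C@@](C)(O)CC[C@@H]3O[C@]3(C)[C@@H](O)C[C@@H]12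
F9 | step 23 | cis-fused γ-lactone with 13S-hydroxyl | C1C(=O)O[C@H]2/C=C(\C)C/C=C/[C@@](C)(O)CC[C@@H]3O[C@]3(C)[C@@H](O)C[C@@H]12
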